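**Retrosynthetic overview**

1. Numbering follows bicyclo[3.3.1]nonane: C1 prenyl bridgehead, C2 ketone, C3 aroyl carbon, C4 enol carbon, C5 geranyl bridgehead, C6 CH2, C7 CH(geranyl), C8 CMe2, C9 bridging ketone; ring A = C1-C9-C5-C6-C7-C8, ring B = C1-C2-C3-C4-C5-C9.
2. Endgame: the target comes from its C4 ethyl enol ether by hydrolysis and desilylation, after the aroyl group is put on C3 by vinyl lithiation and acylation.
3. Key disconnection: bonds C1–C9 (ring A) and C4–C5 (ring B) are cut together, which opens the bicycle to an acyclic ynone ester whose only fixed stereocenter is C7. The enabling feature is that C9 is an acyl carbon flanked by both bridgeheads and the ring B enol carbon C4 is the alkoxy-bearing carbon of a C2 ynone at the same oxidation level, so C1 and then C5 can act in turn as enolate carbons.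
4. Chain assembly: C5–C6 by ester enolate alkylation of an iodide, the C2 ynone from a Weinreb amide, the C1 prenyl by lactone alkylation, and C7 by auxiliary-controlled geranylation of a 3,3-dimethylglutarate (C6-C7-C8-C1-C2).
5. Ring order: no carbocycle exists before the key step; ring A and then ring B form in that one operation (a temporary δ-lactone only carries the chain).

Key step: step 10

Remark on the chemistry: the carbons that become C1 and C5 are carried as epimer mixtures up to step 10, where both are trigonal enolate carbons. The enol of the target is drawn as in the given structure; its tautomers interconvert.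

**Step 1**
Reactants: 1 monomethyl 3,3-dimethylglutarate; 2 (4S)-4-benzyl-1,3-oxazolidin-2-one
Product: 4 methyl 5-[(4S)-4-benzyl-2-oxo-1,3-oxazolidin-3-yl]-3,3-dimethyl-5-oxopentanoate, via mixed pivalic anhydride 3 (not isolated)
Conditions: PivCl, Et3N, THF, −20 °C; then 2, LiCl, −20 °C to rt
Reagents that add atoms: pivaloyl chloride, CC(C)(C)C(Cl)=O (its atoms appear only in 3)
Why: N-acylation of an oxazolidinone through a mixed pivalic anhydride with LiCl/Et3N activation, in which the nitrogen attacks the less hindered CH2–C=O carbonyl of 3; no stereocenter is formed.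

**Step 2**
Reactants: 4 imide ester; 5 geranyl bromide
Product: 6 methyl (4S,6E)-4-{[(4S)-4-benzyl-2-oxo-1,3-oxazolidin-3-yl]carbonyl}-3,3,7,11-tetramethyldodeca-6,10-dienoate
Conditions: NaN(SiMe3)2, THF, −78 °C; then 5, −78 to −30 °C
Reagents that add atoms: none
Why: Evans asymmetric alkylation, in which the chelated Z sodium enolate of the imide (the methyl ester is far less acidic and stays untouched) is alkylated by the allylic bromide on the face opposite the benzyl group, which sets the future C7 (S here, R in the target only through a change of CIP priorities).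

**Step 3**
Reactants: 6 alkylated imide
Product: 8 (5S)-5-[(2E)-3,7-dimethylocta-2,6-dien-1-yl]-4,4-dimethyloxan-2-one, via hydroxy ester 7 (not isolated)
Conditions: NaBH4, THF/H2O (4:1), 0 °C to rt; then pyridinium p-toluenesulfonate (cat.), toluene, 50 °C
Reagents that add atoms: none
Why: Reductive removal of the auxiliary with NaBH4 in wet THF should reduce only the imide carbonyl to the primary alcohol (methyl ester and alkenes survive), and the δ-hydroxy ester 7 lactonizes under mild acid with help from the gem-dimethyl group; the stereocenter is not touched.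

**Step 4**
Reactants: 8 lactone; 9 prenyl bromide
Product: 10 (5S)-5-[(2E)-3,7-dimethylocta-2,6-dien-1-yl]-4,4-dimethyl-3-(3-methylbut-2-en-1-yl)oxan-2-one (both C3 epimers)
Conditions: LiN(i-Pr)2, THF, −78 °C; then 9, DMPU, −78 to −30 °C
Reagents that add atoms: none
Why: Alkylation of a lactone lithium enolate with an allylic bromide at the only enolizable position (the future C1); the new center forms as an epimer mixture, which is irrelevant because it is enolized again in step 10.

**Step 5**
Reactants: 10 prenylated lactone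
Product: 11 (4S,6E)-4-(hydroxymethyl)-N-methoxy-N,3,3,7,11-pentamethyl-2-(3-methylbut-2-en-1-yl)dodeca-6,10-dienamide
Conditions: MeNHOMe·HCl, i-PrMgCl, THF, −20 to 0 °C
Reagents that add atoms: N,O-dimethylhydroxylamine hydrochloride, CNOC.Cl
Why: Weinreb aminolysis of a lactone with the magnesium amide of N,O-dimethylhydroxylamine opens the ring to the hydroxy amide and frees the C6 alcohol; no stereocenter is affected.

**Step 6**
Reactants: 11 hydroxy Weinreb amide
Product: 12 (4S,6E)-4-(iodomethyl)-N-methoxy-N,3,3,7,11-pentamethyl-2-(3-methylbut-2-en-1-yl)dodeca-6,10-dienamide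
Conditions: I2, PPh3, imidazole, CH2Cl2, 0 °C, dark; used at once
Reagents that add atoms: iodine, II
Why: Garegg–Samuelsson (Appel-type) iodination of a primary alcohol under buffered conditions that spare the alkenes; substitution at the CH2 group leaves C7 untouched.

**Step 7**
Reactants: 13 ethyl acetate; 5 geranyl bromide
Product: 14 ethyl (4E)-5,9-dimethyldeca-4,8-dienoate
Conditions: LiN(i-Pr)2, THF, −78 °C; then 5, DMPU, −78 to −20 °C
Reagents that add atoms: none
Why: Alkylation of the lithium enolate of ethyl acetate with a primary allylic bromide (SN2, E geometry retained).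

**Step 8**
Reactants: 12 iodide; 14 ethyl (4E)-5,9-dimethyldeca-4,8-dienoate
Product: 15 ethyl (4R)-2,4-bis[(2E)-3,7-dimethylocta-2,6-dien-1-yl]-7-[methoxy(methyl)amino]-5,5-dimethyl-6-(3-methylbut-2-en-1-yl)-7-oxoheptanoate
Conditions: 14, LiN(i-Pr)2, THF, −78 °C; then 12, DMPU, −78 to −20 °C
Reagents that add atoms: none
Why: Alkylation of an ester lithium enolate with a primary iodide forms C5–C6; the new center (future C5) is an irrelevant epimer mixture because it is enolized in step 10, and the hindered Weinreb amide should not be attacked at low temperature.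

**Step 9**
Reactants: 15 ester Weinreb amide; 16 ethoxyacetylene
Product: 17 ethyl (4R)-2,4-bis[(2E)-3,7-dimethylocta-2,6-dien-1-yl]-9-ethoxy-5,5-dimethyl-6-(3-methylbut-2-en-1-yl)-7-oxonon-8-ynoate
Conditions: 16, EtMgBr, THF, 0 °C to rt; then 15, 0 °C to rt; pH 7 buffer
Reagents that add atoms: none
Why: Weinreb ketone synthesis with an alkynyl Grignard reagent, in which the chelated tetrahedral intermediate stops at the ynone stage and alkynylmagnesium halides should not add to an α-branched ethyl ester under these conditions.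

**Step 10**
Reactants: 17 acyclic ynone ester
Product: 19 (1R,5S,7R)-4-ethoxy-5,7-bis[(2E)-3,7-dimethylocta-2,6-dien-1-yl]-8,8-dimethyl-1-(3-methylbut-2-en-1-yl)bicyclo[3.3.1]non-3-ene-2,9-dione, via monocyclic ynone diketone 18 (not isolated)
Conditions: KN(SiMe3)2 (1.3 equiv), THF, −78 to 0 °C; then AcOH
Reagents that add atoms: none
Why: Proposed new method: KN(SiMe3)2 removes C1–H, the only ketone α-hydrogen (about five pKa units more acidic than the ester α-hydrogen at C5), and the tetrasubstituted enolate acylates on the C9 ethyl ester (Dieckmann condensation, 6-(enolexo)-exo-trig, closes ring A) to give 18; the ethoxide set free then deprotonates C5–H of the new cyclohexanone, this enolate adds through carbon to C4, the ethoxy-bearing alkyne carbon of the ynone held axially on C1 (carba-Michael addition, 6-(enolendo)-endo-dig, anti addition, closes ring B), and protonation of the vinyl anion gives the vinylogous ester 19. The closest known reaction types are domino Dieckmann cyclizations of acyclic keto esters to bicyclo[3.3.1]nonane triones and 6-endo-dig carbocyclizations of cyclohexanone enol derivatives onto alkynes tethered at the α' carbon (known with gold catalysis); new is their combination through an ynone that keeps C3 non-acidic and C4 at the acyl oxidation level. C1 is set in the chair transition state of the Dieckmann closure with the C7 geranyl equatorial: ring carbon C7 should lie gauche to the slim alkynyl enolate arm and not to the prenyl CH2 (allylic strain), so the acyl arm becomes axial and trans to the geranyl, and because this closure is reversible under ethoxide while only this epimer can bridge through a chair–chair transition state, the other epimer should be recycled. C5 is set by the bridge itself, since C4 can only reach the enolate face that carries the axial acyl arm on C1. The step needs carbon and not oxygen attack of the C9 enolate on C4, secured by the axial arm that places C4 over C5 while the enolate oxygen lies in the plane of ring A; it also needs ethoxide to spare the C2 and C9 carbonyls, secured because its fastest reaction, conjugate addition to C4, only exchanges one ethoxy group for another in the addition–elimination that follows (ester and ynol ether carry the same ethoxy group).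

**Step 11**
Reactants: 20 3,4-dihydroxybenzoic acid
Product: 21 tert-butyldimethylsilyl 3,4-bis[(tert-butyldimethylsilyl)oxy]benzoate
Conditions: TBSCl, imidazole, DMF, rt
Reagents that add atoms: tert-butyldimethylsilyl chloride, CC(C)(C)[Si](C)(C)Cl
Why: Exhaustive silylation of both phenols and the carboxylic acid (silyl ether and silyl ester formation).

**Step 12**
Reactants: 21 tris-silyl compound
Product: 22 3,4-bis[(tert-butyldimethylsilyl)oxy]benzoyl chloride
Conditions: (COCl)2, DMF (cat.), CH2Cl2, 0 °C to rt
Reagents that add atoms: oxalyl chloride, ClC(=O)C(Cl)=O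
Why: Direct conversion of a silyl ester into the acid chloride with oxalyl chloride and catalytic DMF under neutral conditions that keep the aryl silyl ethers.

**Step 13**
Reactants: 19 bicyclic vinylogous ester; 22 aroyl chloride
Product: 23 (1S,5S,7R)-3-{3,4-bis[(tert-butyldimethylsilyl)oxy]benzoyl}-4-ethoxy-5,7-bis[(2E)-3,7-dimethylocta-2,6-dien-1-yl]-8,8-dimethyl-1-(3-methylbut-2-en-1-yl)bicyclo[3.3.1]non-3-ene-2,9-dione
Conditions: lithium 2,2,6,6-tetramethylpiperidide, THF, −78 °C; then 22, −78 to −40 °C
Reagents that add atoms: none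
Why: Lithiation of the C3 vinyl hydrogen of a 4-alkoxybicyclo[3.3.1]non-3-ene-2,9-dione (both bridgeheads are quaternary, so no other acidic site competes) and C-acylation of the vinyllithium with the aroyl chloride, a known way to install the C3 aroyl group in this compound class.

**Step 14**
Reactants: 23 aroylated enol ether
Product: 24 target, (1S,5S,7R)-3-(3,4-dihydroxybenzoyl)-4-hydroxy-5,7-bis[(2E)-3,7-dimethylocta-2,6-dien-1-yl]-8,8-dimethyl-1-(3-methylbut-2-en-1-yl)bicyclo[3.3.1]non-3-ene-2,9-dione
Conditions: LiOH, H2O/1,4-dioxane, 80 °C, argon; then dilute HCl to pH 3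
Reagents that add atoms: water, O
Why: Hydroxide adds to C4 of the 2-aroyl vinylogous ester and expels ethoxide (addition–elimination) while also cleaving the aryl silyl ethers, and acidification gives the enolized trione; no stereocenter is touched.

**Compound list**

1 | monomethyl 3,3-dimethylglutarate (5-methoxy-3,3-dimethyl-5-oxopentanoic acid) | COC(=O)CC(C)(C)CC(=O)O | starting material
2 | (4S)-4-benzyl-1,3-oxazolidin-2-one | O=C1N[C@@H](Cc2ccccc2)CO1 | starting material
3 | mixed pivalic anhydride of 1 | COC(=O)CC(C)(C)CC(=O)OC(=O)C(C)(C)C | intermediate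
4 | methyl 5-[(4S)-4-benzyl-2-oxo-1,3-oxazolidin-3-yl]-3,3-dimethyl-5-oxopentanoate | COC(=O)CC(C)(C)CC(=O)N1[C@@H](Cc2ccccc2)COC1=O | intermediate
5 | geranyl bromide, (2E)-1-bromo-3,7-dimethylocta-2,6-diene | CC(C)=CCC/C(C)=C/CBr | starting material
6 | methyl (4S,6E)-4-{[(4S)-4-benzyl-2-oxo-1,3-oxazolidin-3-yl]carbonyl}-3,3,7,11-tetramethyldodeca-6,10-dienoate | COC(=O)CC(C)(C)[C@H](C/C=C(\C)CCC=C(C)C)C(=O)N1[C@@H](Cc2ccccc2)COC1=O | intermediate
7 | methyl (4S,6E)-4-(hydroxymethyl)-3,3,7,11-tetramethyldodeca-6,10-dienoate | COC(=O)CC(C)(C)[C@H](C/C=C(\C)CCC=C(C)C)CO | intermediate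
8 | (5S)-5-[(2E)-3,7-dimethylocta-2,6-dien-1-yl]-4,4-dimethyloxan-2-one | O=C1CC(C)(C)[C@H](C/C=C(\C)CCC=C(C)C)CO1 | intermediate
9 | prenyl bromide, 1-bromo-3-methylbut-2-ene | CC(C)=CCBr | starting material
10 | (5S)-5-[(2E)-3,7-dimethylocta-2,6-dien-1-yl]-4,4-dimethyl-3-(3-methylbut-2-en-1-yl)oxan-2-one, both C3 epimers | O=C1C(CC=C(C)C)C(C)(C)[C@H](C/C=C(\C)CCC=C(C)C)CO1 | intermediate
11 | (4S,6E)-4-(hydroxymethyl)-N-methoxy-N,3,3,7,11-pentamethyl-2-(3-methylbut-2-en-1-yl)dodeca-6,10-dienamide, both C2 epimers | CON(C)C(=O)C(CC=C(C)C)C(C)(C)[C@H](C/C=C(\C)CCC=C(C)C)CO | intermediate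
12 | (4S,6E)-4-(iodomethyl)-N-methoxy-N,3,3,7,11-pentamethyl-2-(3-methylbut-2-en-1-yl)dodeca-6,10-dienamide, both C2 epimers | CON(C)C(=O)C(CC=C(C)C)C(C)(C)[C@H](C/C=C(\C)CCC=C(C)C)CI | intermediate
13 | ethyl acetate | CCOC(C)=O | starting material
14 | ethyl (4E)-5,9-dimethyldeca-4,8-dienoate | CCOC(=O)CC/C=C(\C)CCC=C(C)C | intermediate
15 | ethyl (4R)-2,4-bis[(2E)-3,7-dimethylocta-2,6-dien-1-yl]-7-[methoxy(methyl)amino]-5,5-dimethyl-6-(3-methylbut-2-en-1-yl)-7-oxoheptanoate, epimers at C2 and C6 | CON(C)C(=O)C(CC=C(C)C)C(C)(C)[C@H](C/C=C(\C)CCC=C(C)C)CC(C/C=C(\C)CCC=C(C)C)C(=O)OCC | intermediate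
16 | ethoxyacetylene | CCOC#C | starting material
17 | ethyl (4R)-2,4-bis[(2E)-3,7-dimethylocta-2,6-dien-1-yl]-9-ethoxy-5,5-dimethyl-6-(3-methylbut-2-en-1-yl)-7-oxonon-8-ynoate, epimers at C2 and C6 | CCOC#CC(=O)C(CC=C(C)C)C(C)(C)[C@H](C/C=C(\C)CCC=C(C)C)CC(C/C=C(\C)CCC=C(C)C)C(=O)OCC | intermediate
18 | (2S,4R)-2-(3-ethoxyprop-2-ynoyl)-4,6-bis[(2E)-3,7-dimethylocta-2,6-dien-1-yl]-3,3-dimethyl-2-(3-methylbut-2-en-1-yl)cyclohexan-1-one, acyl group trans to the C4 geranyl, C6 epimers | CC(C)=CCC/C(C)=C/C[C@@H]1CC(C/C=C(\C)CCC=C(C)C)C(=O)[C@@](CC=C(C)C)(C(=O)C#COCC)C1(C)C | intermediate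
19 | (1R,5S,7R)-4-ethoxy-5,7-bis[(2E)-3,7-dimethylocta-2,6-dien-1-yl]-8,8-dimethyl-1-(3-methylbut-2-en-1-yl)bicyclo[3.3.1]non-3-ene-2,9-dione, C7 geranyl on the side of the C9 bridge | CC(C)=CCC/C(C)=C/C[C@@H]1C[C@]2(C/C=C(\C)CCC=C(C)C)C(=O)[C@@](CC=C(C)C)(C(=O)C=C2OCC)C1(C)C | intermediate
20 | 3,4-dihydroxybenzoic acid | OC(=O)c1ccc(O)c(O)c1 | starting material
21 | tert-butyldimethylsilyl 3,4-bis[(tert-butyldimethylsilyl)oxy]benzoate | CC(C)(C)[Si](C)(C)OC(=O)c1ccc(O[Si](C)(C)C(C)(C)C)c(O[Si](C)(C)C(C)(C)C)c1 | intermediate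
22 | 3,4-bis[(tert-butyldimethylsilyl)oxy]benzoyl chloride | CC(C)(C)[Si](C)(C)Oc1ccc(C(Cl)=O)cc1O[Si](C)(C)C(C)(C)C | intermediate
23 | (1S,5S,7R)-3-{3,4-bis[(tert-butyldimethylsilyl)oxy]benzoyl}-4-ethoxy-5,7-bis[(2E)-3,7-dimethylocta-2,6-dien-1-yl]-8,8-dimethyl-1-(3-methylbut-2-en-1-yl)bicyclo[3.3.1]non-3-ene-2,9-dione (same spatial arrangement as 19) | CC(C)=CCC/C(C)=C/C[C@@H]1C[C@]2(C/C=C(\C)CCC=C(C)C)C(=O)[C@@](CC=C(C)C)(C(=O)C(C(=O)c3ccc(O[Si](C)(C)C(C)(C)C)c(O[Si](C)(C)C(C)(C)C)c3)=C2OCC)C1(C)C | intermediate
24 | CNP0125932.1, (1S,5S,7R)-3-(3,4-dihydroxybenzoyl)-4-hydroxy-5,7-bis[(2E)-3,7-dimethylocta-2,6-dien-1-yl]-8,8-dimethyl-1-(3-methylbut-2-en-1-yl)bicyclo[3.3.1]non-3-ene-2,9-dione | CC(C)=CCC/C(C)=C/C[C@@H]1C[C@]2(C/C=C(\C)CCC=C(C)C)C(=O)[C@@](CC=C(C)C)(C(=O)C(C(=O)c3ccc(O)c(O)c3)=C2O)C1(C)C | target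

**Step count and risks**

Total step count: 14. Longest linear sequence: 11 steps (1, 2, 3, 4, 5, 6, 8, 9, 10, 13, 14).

Steps most likely to fail:

1. Step 10. The hindered C1–H may enolize too slowly, so that the amide base adds to the ynone instead. The Dieckmann closure may show poor facial selectivity at C1, the C9 enolate may attack C4 through oxygen, or ethoxide may cleave the new β-diketone by retro-Claisen reaction. The fallback sets out from 17 and comes back at 19, with the two rings closed in separate, known operations. The Dieckmann condensation alone is run with LiN(SiMe3)2 in THF at low temperature and quenched cold with AcOH, and 18 is isolated. Its only enolizable position is silylated (TBSOTf, Et3N, CH2Cl2, −78 °C) to the silyl enol ether F1. Ring B is then closed by the gold-catalyzed 6-endo-dig carbocyclization of silyl enol ethers onto alkynes ([(2-biphenylyl)di-tert-butylphosphine]AuCl, AgN(SO2CF3)2, wet acetone/CH2Cl2, rt), which should give 19 after loss of the silyl group.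

2. Step 8. Substitution at the β-branched CH2–I next to the crowded C7/C8 region may be slow, and the iodide may be lost through cyclization of the amide oxygen onto C6 (return to the lactone). The fallback sets out from 11 and comes back at 15 without any leaving group on C6. Dess–Martin oxidation gives the aldehyde F2. A Wittig reaction with the stabilized ylide F3 (made from ethyl (triphenylphosphoranylidene)acetate and 5 by alkylation and transylidation) in toluene gives the α,β-unsaturated ester F4. Copper hydride conjugate reduction (Cu(OAc)2, 1,2-bis(diphenylphosphino)benzene, polymethylhydrosiloxane, t-BuOH, toluene) then gives 15, since the isolated trisubstituted alkenes and the Weinreb amide are not reduced.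

3. Step 9. Addition to the very hindered Weinreb amide may be incomplete, and the ester may be attacked when the reaction is forced. The fallback sets out from 12 and 14 and comes back at 17, with the C9 carbonyl protected as its carboxylate during the addition. Ester 14 is saponified (LiOH, THF/H2O) to (4E)-5,9-dimethyldeca-4,8-dienoic acid F5. Its dianion (LiN(i-Pr)2, 2 equiv, THF/DMPU) is alkylated by 12 to the acid Weinreb amide F6. Excess LiC≡COEt (THF, −78 to −20 °C; the lithium carboxylate is inert) gives the ynone acid F7, and EtI, K2CO3 in DMF gives 17.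

**Further compounds**

F1 | step 10 | tert-butyldimethylsilyl enol ether of 18 (C9–OSi, C9=C5 double bond; configuration at C1 and C7 as in 18) | CC(C)=CCC/C(C)=C/C[C@@H]1CC(C/C=C(\C)CCC=C(C)C)=C(O[Si](C)(C)C(C)(C)C)[C@@](CC=C(C)C)(C(=O)C#COCC)C1(C)C
F2 | step 8 | (4S,6E)-4-formyl-N-methoxy-N,3,3,7,11-pentamethyl-2-(3-methylbut-2-en-1-yl)dodeca-6,10-dienamide | CON(C)C(=O)C(CC=C(C)C)C(C)(C)[C@H](C/C=C(\C)CCC=C(C)C)C=O
F3 | step 8 | ethyl (4E)-5,9-dimethyl-2-(triphenylphosphoranylidene)deca-4,8-dienoate | CCOC(=O)C(C/C=C(\C)CCC=C(C)C)=P(c1ccccc1)(c1ccccc1)c1ccccc1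
F4 | step 8 | 2,3-didehydro derivative of 15 (C5=C6 double bond, either geometry; C7 as in 15) | CON(C)C(=O)C(CC=C(C)C)C(C)(C)[C@H](C/C=C(\C)CCC=C(C)C)C=C(C/C=C(\C)CCC=C(C)C)C(=O)OCC
F5 | step 9 | (4E)-5,9-dimethyldeca-4,8-dienoic acid | CC(C)=CCC/C(C)=C/CCC(O)=O
F6 | step 9 | (4R)-2,4-bis[(2E)-3,7-dimethylocta-2,6-dien-1-yl]-7-[methoxy(methyl)amino]-5,5-dimethyl-6-(3-methylbut-2-en-1-yl)-7-oxoheptanoic acid | CON(C)C(=O)C(CC=C(C)C)C(C)(C)[C@H](C/C=C(\C)CCC=C(C)C)CC(C/C=C(\C)CCC=C(C)C)C(O)=O
F7 | step 9 | (4R)-2,4-bis[(2E)-3,7-dimethylocta-2,6-dien-1-yl]-9-ethoxy-5,5-dimethyl-6-(3-methylbut-2-en-1-yl)-7-oxonon-8-ynoic acid | CCOC#CC(=O)C(CC=C(C)C)C(C)(C)[C@H](C/C=C(\C)CCC=C(C)C)CC(C/C=C(\C)CCC=C(C)C)C(O)=O
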